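## The problem

Target 21 is an 8-epi-drimane: a trans-fused decalin (rings A and B; C5–H α, C10 methyl β, C9–H α, C8 with an α-methyl and an axial β-hydroxyl) whose C9 carries, through the exocyclic methine C11, a five-membered ring C1'–C5' (C1' alkylidene carbon, C2' enol carbon, C3' CH, C4' ketone, C5' chlorine-bearing carbon). The four contiguous decalin stereocentres are a classical terpenoid array that the chiral pool can supply, with only C8 inverted relative to the common 8α-oxygenated series. The difficulty lies in the side ring: the trisubstituted C11=C1' alkene must hold the bulky decalin cis to C2' and H11 cis to C5', and condensation of a C11 aldehyde with a cyclopentane-1,3-dione cannot deliver this, because such a dione reacts at C3' between its carbonyls. C5' is separated from C9 by the alkene, so the decalin cannot be relied on to control it and a reagent or catalyst must. Once the ring is a chlorinated vinylogous acid, C5' is allylic and α to a carbonyl and therefore open to enolization and halide exchange, so chlorine has to enter late, stereospecifically, and never meet base or excess halide at the free dione stage. The tertiary C8 alcohol ionizes in strong acid, and a β-hydroxy aldehyde on the way to the side chain is prone to retro-aldol cleavage and C9 epimerization. The feature that opens the problem is the ring bond C1'–C5', which joins the alkylidene carbon to the heteroatom-bearing stereocentre with H11 cis to C5': this is the pattern left by syn addition of hydrogen and a carbonyl carbon across a C11≡C1' alkyne, so an alkynal with the three-atom tether C2'–C3'–C4' is the natural precursor.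

## Retrosynthesis

**Target 21 from chloride 20.** Only C–O bonds are cut: the dioxolanes at C2' and C4' and the triethylsilyl ether at C8. Keeping both ring carbonyls masked until the last operation means that the acidic, epimerizable α-chloro vinylogous acid exists only as the final product. The forward step must open both ketals in aqueous acid without a nucleophilic counter-ion and without ionizing C8.

**Chloride 20 from carbinol 19.** The C5'–Cl bond is traced to a C5' carbinol of opposite configuration. Substitution at the bis-ketal stage is preferred to substitution after hydrolysis. C5' in 19 cannot enolize and has no β-hydrogen, so elimination is excluded, and its SN2' position C11 is buried under the decalin. The forward reaction must be a clean SN2 at a carbon flanked by a ketal.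

**Carbinol 19 from alkynyl aldehyde 18 (key cut).** The ring bond C1'–C5' and the C11–H bond are removed together, which unravels the ring to the acyclic alkynyl aldehyde 18. Neighbouring cuts (olefination of a cyclopentanone at C1', or closure through a preformed vinyl metal) leave the alkene geometry to thermodynamics or need a stereodefined vinyl halide. The reductive alkyne–aldehyde coupling fixes the geometry by mechanism and sets C5' in the same event, so one ring, one alkene geometry and one stereocentre disappear at once. The forward reaction must couple faster than it hydrogenates and must select one aldehyde face.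

**Aldehyde 18 from alcohol 17, ether 16 and ynone 15.** These are functional-group changes only. The C5' aldehyde comes from primary alcohol 17, which is released from its 4-methoxybenzyl ether 16. The C2' dioxolane comes from the carbonyl of ynone 15. The ketals keep C2' and C4' at their final oxidation level, so no redox step follows the key step, and they remove every enolizable or Michael-acceptor site from the cyclization substrate.

**Ynone 15 from alkyne 8 and amide 13.** The C1'–C2' bond is cut between acetylide 14, formed from alkyne 8, and Weinreb amide 13. This is the convergent junction: it joins the terpenoid half and the four-carbon chain C2'–C5' in one step without over-addition.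

**Amide 13 from ester 12, keto ester 10, chloride 9 and diol 11.** The amide comes from ester 12, the C4' dioxolane from keto ester 10 and ethylene glycol 11, and the C5' ether oxygen from chloride displacement on ethyl 4-chloroacetoacetate 9. All four chain carbons come from one commodity chemical.

**Alkyne 8 from aldehydes 7 and 6, triol 5, hydroxy lactone 4, lactone 2 and sclareolide 1.** The alkyne carbon C1' is added to the silylated C11 aldehyde 7 by one-carbon homologation. The free hydroxy aldehyde 6 arises by excising C12 of the lactone: hydroxylation to 4, reduction to triol 5, glycol cleavage. The 8β-oxygen comes from acid epimerization of (+)-sclareolide 1 to lactone 2. Turning the lactone CH2–C(=O) unit directly into the alkyne would save a carbon cycle but needs an unreliable dehydration at a neopentyl position; the longer sequence uses only standard operations.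

## Roads not taken

Alternative 1: The cut is the C1–C10 bond of ring A. The phenolate of bromophenol A1, 5-(5-bromo-2-methylpentan-2-yl)-2,4-dimethylphenol, ion-paired with an N-(9-anthracenylmethyl)cinchoninium or -cinchonidinium cation (the one chosen for the required face), would alkylate itself at the methyl-bearing para carbon and give the cross-conjugated dienone A2, 11-nordrima-5,8-dien-7-one. Its merits are real: the quaternary C10 centre is made catalytically from the flat, cheap aromatic A1, either enantiomer is within reach, and nothing depends on the supply of a natural product. In those respects this road is better than the chosen plan. Its weak points are that C-alkylation of A1 competes with O-alkylation and with attack at the ortho carbon, and that the closure is a fused ring formation onto the carbon next to the tether, where control by a loose ion pair is uncertain. Dienone A2 also lacks C11, carries a C7 ketone that has to be removed, and leaves C5, C8 and C9 to be set beside the quaternary centre, so many redox and C–C bond-forming steps separate A2 from an intermediate such as 7. Against this the chosen plan sets the fact that 1 delivers C5, C9 and C10 ready-made and C8 after one step.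

Alternative 2: The cuts are C4–C5 and C9–C10. SnCl4 complexed with (R)-2-benzyloxy-2'-hydroxy-1,1'-binaphthyl would protonate the terminal alkene of the acyclic keto ester A3, methyl (E)-7,11-dimethyl-3-oxododeca-6,10-dienoate, and the chair–chair cascade would end on the enol carbon to give the trans-fused keto ester A4, methyl 8-oxo-12-nordriman-11-oate. The merits are considerable. Polyene A3 is achiral and simple, two rings and three stereocentres form in one step, and C11 arrives on C9 at the ester level, so no carbon is cut off and re-added. Methyl addition to the C8 ketone of A4 from the equatorial α side (the β face is shielded by the axial C10 methyl) would give the 8β-hydroxyl directly, with no epimerization step. The path from A4 to alkyne 8 would be about as short as the path from 1, possibly shorter. The weak points are that the chiral acid is used stoichiometrically, that enantioselectivity with a β-keto ester terminator is uncertain (O- versus C-termination, partial cyclization of A3), and that methyl addition to the β-keto ester A4 competes with enolization. The chosen plan sets against this a secure absolute configuration and degradation steps that are each established on sclareolide.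

Alternative 3: The cut is C8–C9 of ring B. SmI2 would reduce the C–Br bond of bromo ester A5, ethyl bromo[1,3,3-trimethyl-2-(3-oxobutyl)cyclohexyl]acetate with the C10 methyl trans to C5–H, and the samarium enolate would add to the side-chain methyl ketone through a chelated chair to give hydroxy ester A6, ethyl 8β-hydroxydriman-11-oate. Its merit is that the hindered C8–C9 bond and the cis C8–O/C9–C11 relationship that the target needs form together under mild conditions. Hydroxy ester A6 also lies one reduction away from hydroxy aldehyde 6. Its weak point is that A5 already contains C5 and the quaternary C10 in defined relative and absolute configuration. The stereochemical problem is moved into A5, which needs its own enantioselective synthesis. The chosen plan reaches the same array from 1 in one epimerization and three degradation steps.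

None of the three alternatives addresses the alkylidene geometry or C5'. Each would still need a sequence like steps 10–16.

Key step: step 14

**Conventions and assumptions**
- Dec denotes the 8-epi-drimane nucleus attached through C9 (C5–H α, C10 methyl β, C9–H α, C8 with α-CH3 and β-OSiEt3). Dec′ is the same unit with free 8β-OH.
- The route is written for the BINAP antipode that delivers the (5'S)-carbinol 19.
- Assumption: the product of step 16 is written as the C2' enol tautomer of the 1,3-dione, as in the target structure; the tautomers interconvert.

## Route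

Step 1
Reactants: 1 (+)-sclareolide
Product: 2 8-epi-sclareolide
Conditions: H2SO4, HCO2H, rt
Reagents that add atoms: none
Why: Acid-mediated lactone epimerization: protonation ionizes the tertiary C8–O bond and the carboxylic acid recloses on the C8 cation from the β face to the more stable cis-fused γ-lactone (8α-methyl equatorial, no 1,3-diaxial clash with the C10 methyl), a known equilibration of sclareolide; C5, C9 and C10 are not involved.

Step 2
Reactants: 2 8-epi-sclareolide
Product: 4 11-hydroxy-8-epi-sclareolide, via potassium lactone enolate 3 (not isolated)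
Conditions: KN(SiMe3)2, THF, −78 °C; 2-(phenylsulfonyl)-3-phenyloxaziridine, −78 °C; aq. NH4Cl
Reagents that add atoms: 2-(phenylsulfonyl)-3-phenyloxaziridine, O=S(=O)(c1ccccc1)N1OC1c1ccccc1
Why: Davis oxidation of a lactone enolate: the potassium enolate attacks the oxaziridine oxygen to give the α-hydroxy lactone; the new C11 centre is not controlled and need not be, since C12 is cut away in step 4.

Step 3
Reactants: 4 11-hydroxy-8-epi-sclareolide
Product: 5 8-epi-13,14,15,16-tetranorlabdane-8β,11,12-triol
Conditions: LiAlH4, THF, 0 °C to rt
Reagents that add atoms: none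
Why: Hydride reduction of the lactone to the diol opens the ring and frees the tertiary C8 hydroxyl; no stereocentre is touched.

Step 4
Reactants: 5 8-epi-13,14,15,16-tetranorlabdane-8β,11,12-triol
Product: 6 8β-hydroxy-8-epi-driman-11-al
Conditions: NaIO4, THF/H2O, 0 °C to rt
Reagents that add atoms: none
Why: Malaprade glycol cleavage of the 11,12-diol removes C12 as formaldehyde and leaves C11 as the aldehyde; the C8 hydroxyl is 1,3 to the C11 hydroxyl and is not cleaved, and the near-neutral medium avoids retro-aldol opening and C9 epimerization.

Step 5
Reactants: 6 8β-hydroxy-8-epi-driman-11-al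
Product: 7 8β-(triethylsilyloxy)-8-epi-driman-11-al
Conditions: Et3SiOTf, 2,6-lutidine, CH2Cl2, −78 to 0 °C
Reagents that add atoms: triethylsilyl trifluoromethanesulfonate, CC[Si](CC)(CC)OS(=O)(=O)C(F)(F)F
Why: Silyl triflate with a hindered pyridine base silylates the axial tertiary alcohol at low temperature; capping the hydroxyl closes the retro-aldol pathway before any basic step, and 2,6-lutidine does not enolize the α-branched aldehyde.

Step 6
Reactants: 7 8β-(triethylsilyloxy)-8-epi-driman-11-al
Product: 8 alkyne Dec–C11≡C1'H
Conditions: Me3SiCHN2, n-BuLi, THF, −78 to 0 °C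
Reagents that add atoms: trimethylsilyldiazomethane, C[Si](C)(C)C=[N+]=[N-]
Why: Colvin rearrangement: lithiated trimethylsilyldiazomethane adds to the aldehyde, Peterson-type loss of silanolate and N2 gives an alkylidene carbene, and 1,2-hydride shift gives the terminal alkyne (the new carbon is C1'); addition at −78 °C outpaces enolization, so C9 keeps its configuration.

Step 7
Reactants: 9 ethyl 4-chloroacetoacetate
Product: 10 ethyl 4-(4-methoxybenzyloxy)-3-oxobutanoate
Conditions: 4-MeOC6H4CH2OH, NaH (2.2 equiv), THF, 0 °C to rt; aq. NH4Cl
Reagents that add atoms: 4-methoxybenzyl alcohol, COc1ccc(CO)cc1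
Why: Williamson etherification on the sodium enolate of the β-keto ester: the second equivalent of NaH ties up the acidic methylene while the alkoxide displaces the activated α'-chloride by SN2, a standard route to 4-alkoxyacetoacetates.

Step 8
Reactants: 10 ethyl 4-(4-methoxybenzyloxy)-3-oxobutanoate; 11 ethylene glycol
Product: 12 ethyl 2-{2-[(4-methoxybenzyloxy)methyl]-1,3-dioxolan-2-yl}acetate
Conditions: pyridinium p-toluenesulfonate (cat.), benzene, reflux, Dean–Stark
Reagents that add atoms: none
Why: Acid-catalysed dioxolane formation on the ketone of a β-keto ester with azeotropic removal of water; the mild pyridinium acid spares the 4-methoxybenzyl ether.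

Step 9
Reactants: 12 ethyl 2-{2-[(4-methoxybenzyloxy)methyl]-1,3-dioxolan-2-yl}acetate
Product: 13 N-methoxy-N-methyl-2-{2-[(4-methoxybenzyloxy)methyl]-1,3-dioxolan-2-yl}acetamide
Conditions: MeNH(OMe)·HCl, i-PrMgCl, THF, −20 to 0 °C
Reagents that add atoms: N,O-dimethylhydroxylamine hydrochloride, CNOC.Cl
Why: Direct ester aminolysis by the chloromagnesium amide of N,O-dimethylhydroxylamine (Weinreb amide formation); the reaction stops at the chelated tetrahedral intermediate and the ketal is inert to the basic medium.

Step 10
Reactants: 8 alkyne Dec–C11≡C1'H; 13 N-methoxy-N-methyl-2-{2-[(4-methoxybenzyloxy)methyl]-1,3-dioxolan-2-yl}acetamide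
Product: 15 ynone Dec–C11≡C1'–C2'(=O)–C3'H2–C4'(OCH2CH2O)–C5'H2–OCH2C6H4OMe-4, via lithium acetylide 14 (not isolated)
Conditions: n-BuLi, THF, −78 °C; 13, −78 to 0 °C; aq. NH4Cl
Reagents that add atoms: none
Why: Weinreb ketone synthesis forming the C1'–C2' bond: the lithium acetylide adds once and the chelated tetrahedral intermediate survives until quench, so no tertiary alcohol forms and the β-ketal ketone is not exposed to base.

Step 11
Reactants: 15 ynone Dec–C11≡C1'–C2'(=O)–C3'H2–C4'(OCH2CH2O)–C5'H2–OCH2C6H4OMe-4
Product: 16 bis-dioxolane Dec–C11≡C1'–C2'(OCH2CH2O)–C3'H2–C4'(OCH2CH2O)–C5'H2–OCH2C6H4OMe-4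
Conditions: Me3SiOCH2CH2OSiMe3, Me3SiOTf (cat.), CH2Cl2, −78 to −20 °C; pyridine
Reagents that add atoms: 1,2-bis(trimethylsilyloxy)ethane, C[Si](C)(C)OCCO[Si](C)(C)C
Why: Noyori ketalization: the silyl triflate activates the ynone carbonyl toward the bis-silyl ether and irreversible loss of hexamethyldisiloxane drives dioxolane formation under aprotic, base-free, cold conditions that tolerate the existing ketal, the benzyl-type ether and the tertiary silyl ether.

Step 12
Reactants: 16 bis-dioxolane 4-methoxybenzyl ether
Product: 17 primary alcohol Dec–C11≡C1'–C2'(OCH2CH2O)–C3'H2–C4'(OCH2CH2O)–C5'H2OH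
Conditions: DDQ, CH2Cl2/pH 7 phosphate buffer, 0 °C
Reagents that add atoms: none
Why: Oxidative cleavage of the 4-methoxybenzyl ether by DDQ through the benzylic oxocarbenium ion and its hydrolysis; the buffered medium keeps both dioxolanes and the triethylsilyl ether, and the alkyne is inert.

Step 13
Reactants: 17 primary alcohol Dec–C11≡C1'–C2'(OCH2CH2O)–C3'H2–C4'(OCH2CH2O)–C5'H2OH
Product: 18 alkynyl aldehyde Dec–C11≡C1'–C2'(OCH2CH2O)–C3'H2–C4'(OCH2CH2O)–C5'H=O
Conditions: Dess–Martin periodinane, NaHCO3, CH2Cl2, 0 °C to rt
Reagents that add atoms: none
Why: Dess–Martin oxidation of the neopentyl-type primary alcohol under bicarbonate buffer gives the non-enolizable α,α-dialkoxy aldehyde without over-oxidation.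

Step 14
Reactants: 18 alkynyl aldehyde Dec–C11≡C1'–C2'(OCH2CH2O)–C3'H2–C4'(OCH2CH2O)–C5'H=O
Product: 19 (5'S)-alkylidene cyclopentanol bis-dioxolane (Dec cis to C2' and H11 cis to C5')
Conditions: Rh(cod)2OTf (5 mol %), BINAP (5 mol %, antipode giving the (5'S)-carbinol), 2-naphthoic acid (cat.), H2 (1 atm), ClCH2CH2Cl, 45 °C
Reagents that add atoms: none
Why: Hydrogenation strips cyclooctadiene to leave a cationic monovalent rhodium–2,2'-bis(diphenylphosphino)-1,1'-binaphthyl fragment that binds the alkyne and the aldehyde of 18, and oxidative coupling forms C1'–C5' in an oxarhodacyclopentene of trivalent rhodium with the metal on C11 and on the aldehyde oxygen. Acid-assisted hydrogenolysis of the Rh–O and Rh–C11 bonds releases 19 and returns monovalent rhodium, so hydrogen reaches C11 with retention. The closest known reaction type is the rhodium-catalysed hydrogen-mediated reductive cyclization of acetylenic aldehydes of the hex-5-ynal type to 2-alkylidenecycloalkanols, with nickel-catalysed silane-mediated cyclizations as the racemic relatives. The cyclopentane closes 5-exo-dig at the alkyne (5-exo-trig at the carbonyl), and the three-atom tether C2'–C3'–C4' excludes other ring sizes. The C11=C1' geometry is fixed by syn addition of hydrogen and carbon, so H11 ends cis to C5' and the decalin cis to C2'. The new C5' carbinol centre is set by the diphosphine, which differentiates the aldehyde faces in the coupling, with C9 across the alkyne only a secondary bias. The step needs coupling to outrun plain hydrogenation of alkyne or aldehyde; the α,α-dialkoxy aldehyde is unusually electrophilic, which favours oxidative coupling, and the two ketals remove every enolizable or β-eliminable position.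

Step 15
Reactants: 19 (5'S)-alkylidene cyclopentanol bis-dioxolane
Product: 20 (5'R)-chloride bis-dioxolane
Conditions: PPh3, (Cl3C)2CO, CH2Cl2, −20 to 0 °C
Reagents that add atoms: hexachloroacetone, ClC(Cl)(Cl)C(=O)C(Cl)(Cl)Cl
Why: Appel-type chlorination with triphenylphosphine–hexachloroacetone, a combination known to convert allylic alcohols into chlorides with inversion and without allylic shift: chloride displaces the alkoxyphosphonium ion by SN2 and turns the (5'S)-carbinol into the (5'R)-chloride; C5' has no β-hydrogen, so elimination is impossible, and SN2' attack at C11 is blocked by the decalin.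

Step 16
Reactants: 20 (5'R)-chloride bis-dioxolane
Product: 21 CNP0279879.2
Conditions: 1 M aq. H2SO4, THF, rt to 40 °C
Reagents that add atoms: water, O
Why: Aqueous acid hydrolysis: the alkenyl C2' dioxolane and the silyl ether cleave first, and the C4' dioxolane then opens by enol-assisted β-elimination and hydrolysis of the resulting enol ether, which avoids an oxocarbenium ion next to the chlorinated carbon; a non-nucleophilic acid excludes chloride exchange at C5', and the dione settles as the conjugated C2' enol.

## Compound list

1 | (+)-sclareolide | CC1(C)CCC[C@]2(C)[C@H]3CC(=O)O[C@]3(C)CC[C@@H]12 | starting material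
2 | 8-epi-sclareolide (cis-fused lactone, 8β-O, 8α-CH3) | CC1(C)CCC[C@]2(C)[C@H]3CC(=O)O[C@@]3(C)CC[C@@H]12 | intermediate
3 | potassium enolate of 2 (C11=C12 enolate) | CC1(C)CCC[C@]2(C)[C@H]3C=C([O-])O[C@@]3(C)CC[C@@H]12.[K+] | intermediate (not isolated)
4 | 11-hydroxy-8-epi-sclareolide (C11 epimers, not assigned) | CC1(C)CCC[C@]2(C)[C@H]3C(O)C(=O)O[C@@]3(C)CC[C@@H]12 | intermediate
5 | 8-epi-13,14,15,16-tetranorlabdane-8β,11,12-triol (C11 epimers) | CC1(C)CCC[C@]2(C)[C@@H](C(O)CO)[C@@](C)(O)CC[C@@H]12 | intermediate
6 | 8β-hydroxy-8-epi-driman-11-al | CC1(C)CCC[C@]2(C)[C@@H](C=O)[C@@](C)(O)CC[C@@H]12 | intermediate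
7 | 8β-(triethylsilyloxy)-8-epi-driman-11-al | CC1(C)CCC[C@]2(C)[C@@H](C=O)[C@@](C)(O[Si](CC)(CC)CC)CC[C@@H]12 | intermediate
8 | alkyne Dec–C11≡C1'H (9β-ethynyl, 8β-OSiEt3) | CC1(C)CCC[C@]2(C)[C@@H](C#C)[C@@](C)(O[Si](CC)(CC)CC)CC[C@@H]12 | intermediate
9 | ethyl 4-chloroacetoacetate | CCOC(=O)CC(=O)CCl | starting material
10 | ethyl 4-(4-methoxybenzyloxy)-3-oxobutanoate | CCOC(=O)CC(=O)COCc1ccc(OC)cc1 | intermediate
11 | ethylene glycol | OCCO | starting material
12 | ethyl 2-{2-[(4-methoxybenzyloxy)methyl]-1,3-dioxolan-2-yl}acetate | CCOC(=O)CC1(COCc2ccc(OC)cc2)OCCO1 | intermediate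
13 | N-methoxy-N-methyl-2-{2-[(4-methoxybenzyloxy)methyl]-1,3-dioxolan-2-yl}acetamide | CON(C)C(=O)CC1(COCc2ccc(OC)cc2)OCCO1 | intermediate
14 | lithium acetylide of 8 | CC1(C)CCC[C@]2(C)[C@@H](C#C[Li])[C@@](C)(O[Si](CC)(CC)CC)CC[C@@H]12 | intermediate (not isolated)
15 | ynone Dec–C11≡C1'–C2'(=O)–C3'H2–C4'(dioxolane)–C5'H2–O-(4-methoxybenzyl) | CC1(C)CCC[C@]2(C)[C@@H](C#CC(=O)CC3(COCc4ccc(OC)cc4)OCCO3)[C@@](C)(O[Si](CC)(CC)CC)CC[C@@H]12 | intermediate
16 | bis-dioxolane (C2' and C4') 4-methoxybenzyl ether | CC1(C)CCC[C@]2(C)[C@@H](C#CC3(CC4(COCc5ccc(OC)cc5)OCCO4)OCCO3)[C@@](C)(O[Si](CC)(CC)CC)CC[C@@H]12 | intermediate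
17 | bis-dioxolane primary alcohol (C5'H2OH) | CC1(C)CCC[C@]2(C)[C@@H](C#CC3(CC4(CO)OCCO4)OCCO3)[C@@](C)(O[Si](CC)(CC)CC)CC[C@@H]12 | intermediate
18 | bis-dioxolane alkynyl aldehyde (C5'H=O), key-step precursor | CC1(C)CCC[C@]2(C)[C@@H](C#CC3(CC4(C=O)OCCO4)OCCO3)[C@@](C)(O[Si](CC)(CC)CC)CC[C@@H]12 | intermediate
19 | (5'S)-alkylidene cyclopentanol bis-dioxolane, (Z) by CIP, Dec cis to C2' | CC1(C)CCC[C@]2(C)[C@@H](/C=C3\C4(OCCO4)CC5(OCCO5)[C@H]3O)[C@@](C)(O[Si](CC)(CC)CC)CC[C@@H]12 | intermediate
20 | (5'R)-chloride bis-dioxolane, same alkene geometry ((E) by CIP) | CC1(C)CCC[C@]2(C)[C@@H](/C=C3\C4(OCCO4)CC5(OCCO5)[C@@H]3Cl)[C@@](C)(O[Si](CC)(CC)CC)CC[C@@H]12 | intermediate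
21 | CNP0279879.2, (4E,5R)-5-chloro-3-hydroxy-4-{[(1R,2S,4aS,8aS)-2-hydroxy-2,5,5,8a-tetramethyldecahydronaphthalen-1-yl]methylidene}cyclopent-2-en-1-one | CC1(C)CCC[C@]2(C)[C@@H](/C=C3\C(O)=CC(=O)[C@@H]3Cl)[C@@](C)(O)CC[C@@H]12 | target

## Step count and risks

Total: 16 steps. Longest linear sequence: 13 steps (steps 1–6 and 10–16); the chain fragment takes 3 steps (7–9).

**Step 14 (key step).**
- Most likely failure: slow oxidative coupling at an alkyne buried between C9 and the C2' dioxolane, so that plain hydrogenation of the alkyne or the aldehyde takes over; or incomplete facial discrimination at the aldehyde.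
- Fallback: separate ring closure from stereocontrol. From 18, zerovalent nickel catalysis (Ni(cod)2, PBu3, Et3SiH, THF) closes the same C1'–C5' bond with the same syn geometry but without facial control. It gives the C5' triethylsilyl ether F1 as a mixture of C5' epimers. HF·pyridine removes the secondary silyl group selectively and gives 19 together with its (5'R)-epimeric carbinol F2. Dess–Martin oxidation of this mixture converges on the single alkylidene cyclopentanone F3. CBS reduction (2-methyl-CBS-oxazaborolidine, BH3·SMe2, antipode chosen for the (5'S) face) comes back to the route at 19.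

**Step 15.**
- Most likely failure: sluggish SN2 beside the C4' ketal, which lets the alkoxyphosphonium ion ionize, with loss of stereochemical fidelity or allylic transposition.
- Fallback: carry out the substitution α to a carbonyl, where SN2 is strongly accelerated. From 19, aqueous acid (as in step 16) gives the hydroxy dione F4. Acid-catalysed etherification (MeOH, HC(OMe)3, camphorsulfonic acid) under equilibrating conditions should favour the linearly conjugated 2'-O-methyl enol ether F5. Appel chlorination of its α-keto carbinol gives the chloro enol ether F6 with inversion. Aqueous H2SO4 hydrolysis of the enol ether rejoins the route at 21.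

**Step 11.**
- Most likely failure: acid-induced β-elimination of the existing C4' dioxolane to a vinylogous ester, or no reaction at the deactivated, hindered ynone carbonyl.
- Fallback: carry C2' at the alcohol oxidation level. From 15, Luche reduction (NaBH4, CeCl3·7H2O, MeOH) gives the propargylic alcohol F7 (C2' epimers, inconsequential). Silylation (t-BuMe2SiOTf, 2,6-lutidine) gives the tert-butyldimethylsilyl ether F8. DDQ and then Dess–Martin oxidation, as in steps 12 and 13, give the primary alcohol F9 and the ynal F10. The rhodium cyclization of step 14 gives the carbinol F11, and Appel chlorination gives the chloride F12. HF·pyridine removes both silyl groups to give the diol F13. Dess–Martin oxidation of the allylic C2' carbinol gives the enone F14 (the tertiary C8 alcohol is inert). Aqueous acid opens the remaining C4' dioxolane and rejoins the route at 21.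

**Step 6.**
- Most likely failure: enolization of the congested α-branched aldehyde by the lithiated diazo reagent in place of addition, which scrambles C9 or returns starting material.
- Fallback: Corey–Fuchs sequence. From 7, CBr4/PPh3 (CH2Cl2, 0 °C) gives the dibromoalkene F15. n-BuLi (2 equiv, THF, −78 °C) converts it by bromine–lithium exchange and rearrangement directly into the lithium acetylide, so the route is rejoined at 14 and continues with step 10.

## Further compounds

F1 | step 14 | C5' triethylsilyl ether of 19 and of its C5' epimer (mixture at C5') | CC1(C)CCC[C@]2(C)[C@@H](/C=C3\C4(OCCO4)CC5(OCCO5)C3O[Si](CC)(CC)CC)[C@@](C)(O[Si](CC)(CC)CC)CC[C@@H]12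
F2 | step 14 | (5'R)-alkylidene cyclopentanol bis-dioxolane (C5' epimer of 19) | CC1(C)CCC[C@]2(C)[C@@H](/C=C3\C4(OCCO4)CC5(OCCO5)[C@@H]3O)[C@@](C)(O[Si](CC)(CC)CC)CC[C@@H]12
F3 | step 14 | C5' ketone (alkylidene cyclopentanone bis-dioxolane) | CC1(C)CCC[C@]2(C)[C@@H](/C=C3\C4(OCCO4)CC5(OCCO5)C3=O)[C@@](C)(O[Si](CC)(CC)CC)CC[C@@H]12
F4 | step 15 | (5'S)-hydroxy dione, drawn as C2' enol, free 8β-OH | CC1(C)CCC[C@]2(C)[C@@H](/C=C3\C(O)=CC(=O)[C@H]3O)[C@@](C)(O)CC[C@@H]12
F5 | step 15 | 2'-O-methyl enol ether of F4 | CC1(C)CCC[C@]2(C)[C@@H](/C=C3\C(OC)=CC(=O)[C@H]3O)[C@@](C)(O)CC[C@@H]12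
F6 | step 15 | (5'R)-chloro 2'-O-methyl enol ether | CC1(C)CCC[C@]2(C)[C@@H](/C=C3\C(OC)=CC(=O)[C@@H]3Cl)[C@@](C)(O)CC[C@@H]12
F7 | step 11 | propargylic alcohol from 15 (C2' epimers) | CC1(C)CCC[C@]2(C)[C@@H](C#CC(O)CC3(COCc4ccc(OC)cc4)OCCO3)[C@@](C)(O[Si](CC)(CC)CC)CC[C@@H]12
F8 | step 11 | C2' tert-butyldimethylsilyl ether of F7 | CC1(C)CCC[C@]2(C)[C@@H](C#CC(O[Si](C)(C)C(C)(C)C)CC3(COCc4ccc(OC)cc4)OCCO3)[C@@](C)(O[Si](CC)(CC)CC)CC[C@@H]12
F9 | step 11 | C5' primary alcohol (C2' silyl ether, C4' dioxolane) | CC1(C)CCC[C@]2(C)[C@@H](C#CC(O[Si](C)(C)C(C)(C)C)CC3(CO)OCCO3)[C@@](C)(O[Si](CC)(CC)CC)CC[C@@H]12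
F10 | step 11 | alkynyl aldehyde (C2' silyl ether, C4' dioxolane) | CC1(C)CCC[C@]2(C)[C@@H](C#CC(O[Si](C)(C)C(C)(C)C)CC3(C=O)OCCO3)[C@@](C)(O[Si](CC)(CC)CC)CC[C@@H]12
F11 | step 11 | (5'S)-alkylidene cyclopentanol (C2' silyl ether, C4' dioxolane) | CC1(C)CCC[C@]2(C)[C@@H](/C=C3\C(O[Si](C)(C)C(C)(C)C)CC4(OCCO4)[C@H]3O)[C@@](C)(O[Si](CC)(CC)CC)CC[C@@H]12
F12 | step 11 | (5'R)-chloride (C2' silyl ether, C4' dioxolane) | CC1(C)CCC[C@]2(C)[C@@H](/C=C3\C(O[Si](C)(C)C(C)(C)C)CC4(OCCO4)[C@@H]3Cl)[C@@](C)(O[Si](CC)(CC)CC)CC[C@@H]12
F13 | step 11 | (5'R)-chloro diol (free C2' and C8 hydroxyls, C4' dioxolane) | CC1(C)CCC[C@]2(C)[C@@H](/C=C3\C(O)CC4(OCCO4)[C@@H]3Cl)[C@@](C)(O)CC[C@@H]12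
F14 | step 11 | (5'R)-chloro C2' enone with C4' dioxolane | CC1(C)CCC[C@]2(C)[C@@H](/C=C3\C(=O)CC4(OCCO4)[C@@H]3Cl)[C@@](C)(O)CC[C@@H]12
F15 | step 6 | 1,1-dibromoalkene Dec–C11H=CBr2 | CC1(C)CCC[C@]2(C)[C@@H](C=C(Br)Br)[C@@](C)(O[Si](CC)(CC)CC)CC[C@@H]12
A1 | alternative 1 | 5-(5-bromo-2-methylpentan-2-yl)-2,4-dimethylphenol | Oc1cc(C(C)(C)CCCBr)c(C)cc1C
A2 | alternative 1 | 11-nordrima-5,8-dien-7-one | CC1(C)CCC[C@]2(C)C=C(C)C(=O)C=C12
A3 | alternative 2 | methyl (E)-7,11-dimethyl-3-oxododeca-6,10-dienoate | COC(=O)CC(=O)CC/C=C(\C)CCC=C(C)C
A4 | alternative 2 | methyl 8-oxo-12-nordriman-11-oate | CC1(C)CCC[C@]2(C)[C@@H](C(=O)OC)C(=O)CC[C@@H]12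
A5 | alternative 3 | ethyl bromo[1,3,3-trimethyl-2-(3-oxobutyl)cyclohexyl]acetate (C10 methyl trans to C5-H; bromide centre unassigned) | CC1(C)CCC[C@](C)(C(Br)C(=O)OCC)[C@H]1CCC(C)=O
A6 | alternative 3 | ethyl 8β-hydroxydriman-11-oate | CC1(C)CCC[C@]2(C)[C@@H](C(=O)OCC)[C@@](C)(O)CC[C@@H]12
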